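**Strategy.** The C11–O bond of the dihydropyran fused to tropolone ring A is made last. In the key step the free 6′-hydroxyl of a pendant hydroxytropone opens the (10S,11S)-epoxide of the eleven-membered ring at the tertiary carbon C11 with inversion, closing that pyran and releasing the C10 carbinol. This exploits the anti relationship between the secondary C10–OH and the quaternary C11(CH3)–O(tropolone) centre. The precursor is the macrocyclic E-epoxide carrying the finished pyran-fused ring B and, on the C1 methylene, ring A as a hydroxytropone. Its epoxide is set by Shi epoxidation before ring-closing metathesis, and its hydroxyl is unmasked from a 2-(trimethylsilyl)ethyl ether just before cyclisation.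

Key step: step 29

**Remarks**
- Locants C1–C11 are those of the eleven-membered ring: C1 (CH with the ring-A methylene), C2 (CH2), C3 (CMe2), C4=C5, C6 (CH2), C7 (C(CH3)–O), C8 (CH with the ring-B methylene), C9 (CH2), C10 (CH–O), C11 (C(CH3)–O). The same locants are used for open-chain intermediates.
- Tropone carbons carry primed locants: C1′ is the carbonyl carbon, C2′ bears OMe, C4′ bears CH3, C5′ bears the methylene and C6′ bears the oxygen that enters a pyran.
- ArSE is 2-methoxy-4-methyl-1-oxo-6-[2-(trimethylsilyl)ethoxy]cyclohepta-2,4,6-trien-5-yl.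
- Assumption: tautomers of a free tropolone are one compound, so 42 is written as in the target SMILES.
- Compounds 4–6 are racemic; their stereocentres disappear in step 5.
- Consistency check: the (10S,11S)-E-epoxide 40, opened with inversion at C11 and retention at C10, gives the (10S,11R) configuration of 41 and 42.
- The free hydroxytropone is kept masked through the epoxidation and metathesis, because its anion would be oxidised by the dioxirane and would bind the metathesis catalyst.
- Both seven-membered rings come from the same bromotropone 8, so step 24 consumes two molar equivalents of 8 per mole of 34.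

**Tropone building block**

Step 1
Reactants: 1 2-methylphenol
Product: 2 1-methyl-2-[2-(trimethylsilyl)ethoxy]benzene
Conditions: Me3SiCH2CH2OH, PPh3, DIAD, THF, 0 °C → rt
Reagents that add atoms: 2-(trimethylsilyl)ethanol, C[Si](C)(C)CCO
Why: Mitsunobu etherification of the phenol installs the fluoride-labile 2-(trimethylsilyl)ethyl group, which later serves as leaving group on ring B and as mask of the nucleophilic hydroxyl on ring A.

Step 2
Reactants: 2 1-methyl-2-[2-(trimethylsilyl)ethoxy]benzene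
Product: 3 1-methyl-2-[2-(trimethylsilyl)ethoxy]cyclohexa-1,4-diene
Conditions: Li, NH3 (l), t-BuOH, THF, −78 → −33 °C
Reagents that add atoms: none
Why: Birch reduction of an ortho-alkyl aryl ether should give the 2,5-dihydro isomer, in which both donor substituents stay on one tetrasubstituted enol-ether double bond.

Step 3
Reactants: 3 1-methyl-2-[2-(trimethylsilyl)ethoxy]cyclohexa-1,4-diene
Product: 4 7,7-dibromo-1-methyl-6-[2-(trimethylsilyl)ethoxy]bicyclo[4.1.0]hept-3-ene (racemic)
Conditions: CHBr3, KOt-Bu, pentane, −20 → 0 °C; kept cold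
Reagents that add atoms: bromoform, BrC(Br)Br
Why: Dibromocarbene adds chemoselectively to the electron-rich tetrasubstituted enol ether rather than to the disubstituted alkene, and its carbon becomes C5′ of the tropone with the bromine needed for coupling.

Step 4
Reactants: 4 7,7-dibromo-1-methyl-6-[2-(trimethylsilyl)ethoxy]bicyclo[4.1.0]hept-3-ene
Product: 5 7,7-dibromo-1-methyl-6-[2-(trimethylsilyl)ethoxy]bicyclo[4.1.0]heptane-3,4-diol (racemic cis-diol)
Conditions: OsO4 (2 mol%), N-methylmorpholine N-oxide, acetone/H2O, 0 °C → rt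
Reagents that add atoms: osmium tetroxide, O=[Os](=O)(=O)=O; N-methylmorpholine N-oxide, C[N+]1([O-])CCOCC1; water, O
Why: OsO4-catalysed syn-dihydroxylation of the only remaining alkene; the configuration is irrelevant because both carbinol carbons become sp2 in step 5.

Step 5
Reactants: 5 7,7-dibromo-1-methyl-6-[2-(trimethylsilyl)ethoxy]bicyclo[4.1.0]heptane-3,4-diol
Product: 7 5-bromo-2-hydroxy-4-methyl-6-[2-(trimethylsilyl)ethoxy]cyclohepta-2,4,6-trien-1-one, via bicyclic 1,2-dione 6 (not isolated)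
Conditions: (CF3CO)2O, DMSO, CH2Cl2, −60 °C; Et3N, −60 °C → rt
Reagents that add atoms: none
Why: Swern-type oxidation to the 1,2-dione, then base-induced enolisation, electrocyclic opening of the alkoxy-substituted gem-dibromocyclopropane and loss of HBr, is the classical dihalocyclopropane route to 5-bromotropolones; loss of the C7′ proton keeps the silylethyl enol ether.

Step 6
Reactants: 7 5-bromo-2-hydroxy-4-methyl-6-[2-(trimethylsilyl)ethoxy]cyclohepta-2,4,6-trien-1-one
Product: 8 5-bromo-2-methoxy-4-methyl-6-[2-(trimethylsilyl)ethoxy]cyclohepta-2,4,6-trien-1-one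
Conditions: Me3SiCHN2, MeOH/toluene, 0 °C; chromatography
Reagents that add atoms: (trimethylsilyl)diazomethane, C[Si](C)(C)C=[N+]=[N-]
Why: O-Methylation of the tropolone by the diazoalkane; an unsymmetrical tropolone can be alkylated on either oxygen, so 8 is separated from its O-regioisomer, which would converge on the same target.

**West fragment (C5–C9)**

Step 7
Reactants: 9 {[tert-butyl(dimethyl)silyl]oxy}acetaldehyde, 10 ethyl 2-(triphenylphosphoranylidene)propanoate
Product: 11 ethyl (2E)-4-{[tert-butyl(dimethyl)silyl]oxy}-2-methylbut-2-enoate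
Conditions: CH2Cl2, rt
Reagents that add atoms: none
Why: Wittig olefination with a stabilised α-methyl ylide gives the E-trisubstituted enoate.

Step 8
Reactants: 11 ethyl (2E)-4-{[tert-butyl(dimethyl)silyl]oxy}-2-methylbut-2-enoate
Product: 12 (2E)-4-{[tert-butyl(dimethyl)silyl]oxy}-2-methylbut-2-en-1-ol
Conditions: i-Bu2AlH, CH2Cl2, −78 °C; aq. KNaC4H4O6
Reagents that add atoms: none
Why: 1,2-Reduction of the enoate to the allylic alcohol without touching the silyl ether.

Step 9
Reactants: 12 (2E)-4-{[tert-butyl(dimethyl)silyl]oxy}-2-methylbut-2-en-1-ol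
Product: 13 [(2R,3R)-3-({[tert-butyl(dimethyl)silyl]oxy}methyl)-2-methyloxiran-2-yl]methanol
Conditions: Ti(Oi-Pr)4 (10 mol%), D-(−)-diethyl tartrate, t-BuOOH, 4 Å molecular sieves, CH2Cl2, −20 °C
Reagents that add atoms: tert-butyl hydroperoxide, CC(C)(C)OO
Why: Sharpless asymmetric epoxidation; the D-tartrate ligand delivers oxygen to the face that gives the (2R,3R)-epoxy alcohol, which fixes C7 directly and C8 after step 10.

Step 10
Reactants: 13 [(2R,3R)-3-({[tert-butyl(dimethyl)silyl]oxy}methyl)-2-methyloxiran-2-yl]methanol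
Product: 14 (2S,3S)-3-({[tert-butyl(dimethyl)silyl]oxy}methyl)-2-methylpent-4-ene-1,2-diol
Conditions: CH2=CHMgBr, CuI (20 mol%), THF, −40 → 0 °C
Reagents that add atoms: vinylmagnesium bromide, C=C[Mg]Br
Why: Copper-catalysed Grignard opening of the 2,3-epoxy alcohol by SN2 attack at C3, the only non-quaternary epoxide carbon, with inversion; the vinyl group (future C9) and the tertiary carbinol (C7) are set stereospecifically.

Step 11
Reactants: 14 (2S,3S)-3-({[tert-butyl(dimethyl)silyl]oxy}methyl)-2-methylpent-4-ene-1,2-diol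
Product: 16 tert-butyl(dimethyl){[(2S)-2-[(2S)-2-methyloxiran-2-yl]but-3-en-1-yl]oxy}silane, via primary tosylate 15 (not isolated)
Conditions: NaH, 1-(p-toluenesulfonyl)imidazole, THF, 0 °C → rt
Reagents that add atoms: none
Why: Selective sulfonylation of the primary hydroxyl and Williamson closure by the tertiary alkoxide give the 2,2-disubstituted oxirane without touching either stereocentre.

Step 12
Reactants: 16 tert-butyl(dimethyl){[(2S)-2-[(2S)-2-methyloxiran-2-yl]but-3-en-1-yl]oxy}silane
Product: 18 (2S)-3-{[tert-butyl(dimethyl)silyl]oxy}-2-[(2S)-2-methyloxiran-2-yl]propan-1-ol, via epoxy aldehyde 17 (not isolated)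
Conditions: O3, CH2Cl2/MeOH, −78 °C; NaBH4, −78 → 0 °C
Reagents that add atoms: ozone, [O-][O+]=O
Why: Ozonolysis of the only alkene with borohydride reduction in the same flask turns the vinyl group into the C9 hydroxymethyl arm; the aldehyde is reduced cold before its α-centre can epimerise.

Step 13
Reactants: 18 (2S)-3-{[tert-butyl(dimethyl)silyl]oxy}-2-[(2S)-2-methyloxiran-2-yl]propan-1-ol
Product: 19 (2S,3R)-2-({[tert-butyl(dimethyl)silyl]oxy}methyl)-3-methylhex-5-ene-1,3-diol
Conditions: CH2=CHMgBr, CuI (20 mol%), THF, −30 → 0 °C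
Reagents that add atoms: vinylmagnesium bromide, C=C[Mg]Br
Why: Copper-catalysed vinyl Grignard attack at the unsubstituted carbon of the 2,2-disubstituted epoxide installs the allyl group (C6, C5) and reveals the C7 tertiary alcohol with its configuration untouched.

Step 14
Reactants: 19 (2S,3R)-2-({[tert-butyl(dimethyl)silyl]oxy}methyl)-3-methylhex-5-ene-1,3-diol
Product: 20 (2S,3R)-1-{[tert-butyl(dimethyl)silyl]oxy}-2-(iodomethyl)-3-methylhex-5-en-3-ol
Conditions: I2, PPh3, imidazole, CH2Cl2, 0 °C
Reagents that add atoms: iodine, II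
Why: Appel-type (Garegg–Samuelsson) iodination is selective for the primary over the tertiary hydroxyl.

**East fragment (C10–C4)**

Step 15
Reactants: 21 methyl 3,3-dimethylpent-4-enoate
Product: 23 ethyl (2E)-5,5-dimethylhepta-2,6-dienoate, via 3,3-dimethylpent-4-enal 22 (not isolated)
Conditions: i-Bu2AlH, CH2Cl2, −78 °C; then (EtO)2P(O)CH2CO2Et/NaH in THF, −78 °C → rt
Reagents that add atoms: triethyl phosphonoacetate, CCOC(=O)CP(=O)(OCC)OCC
Why: Partial reduction of the ester to its aluminium hemiacetal and Horner–Wadsworth–Emmons olefination in the same flask avoid isolating the volatile aldehyde and give the E-enoate.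

Step 16
Reactants: 23 ethyl (2E)-5,5-dimethylhepta-2,6-dienoate
Product: 24 (2E)-5,5-dimethylhepta-2,6-dien-1-ol
Conditions: i-Bu2AlH, CH2Cl2, −78 °C; aq. KNaC4H4O6
Reagents that add atoms: none
Why: 1,2-Reduction of the enoate to the E-allylic alcohol.

Step 17
Reactants: 24 (2E)-5,5-dimethylhepta-2,6-dien-1-ol
Product: 25 [(2S,3S)-3-(2,2-dimethylbut-3-en-1-yl)oxiran-2-yl]methanol
Conditions: Ti(Oi-Pr)4 (10 mol%), L-(+)-diethyl tartrate, t-BuOOH, 4 Å molecular sieves, CH2Cl2, −20 °C
Reagents that add atoms: tert-butyl hydroperoxide, CC(C)(C)OO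
Why: Sharpless asymmetric epoxidation of the E-allylic alcohol; the L-tartrate ligand gives the (2S,3S)-epoxy alcohol, from which C1 is derived in step 18.

Step 18
Reactants: 25 [(2S,3S)-3-(2,2-dimethylbut-3-en-1-yl)oxiran-2-yl]methanol
Product: 26 (2R,3S)-5,5-dimethyl-3-[(trimethylsilyl)ethynyl]hept-6-ene-1,2-diol
Conditions: Me3SiC≡CH, n-BuLi, Et2AlCl, toluene, 0 °C; then 25, 0 °C → rt
Reagents that add atoms: ethynyltrimethylsilane (as its diethylalane), C#C[Si](C)(C)C
Why: The alkynylalane, bound to the substrate alkoxide, delivers the alkynyl group to C3 of the 2,3-epoxy alcohol with inversion (the established C3 selectivity of organoalanes), creating the C1 stereocentre with the future C11 and C10 attached.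

Step 19
Reactants: 26 (2R,3S)-5,5-dimethyl-3-[(trimethylsilyl)ethynyl]hept-6-ene-1,2-diol
Product: 29 (2S)-2-ethynyl-4,4-dimethylhex-5-en-1-ol, via alkynyl aldehyde 27 (not isolated), via silylalkynyl alcohol 28 (not isolated)
Conditions: NaIO4, THF/pH 7 buffer, 0 °C; NaBH4, MeOH, 0 °C; K2CO3, rt
Reagents that add atoms: none
Why: Periodate cleavage of the 1,2-diol, immediate borohydride reduction of the epimerisable α-alkynyl aldehyde and basic methanolysis of the C-silyl group give the homopropargylic alcohol (future ring-A methylene) in one flask.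

Step 20
Reactants: 29 (2S)-2-ethynyl-4,4-dimethylhex-5-en-1-ol
Product: 30 (2S,3E)-2-(2,2-dimethylbut-3-en-1-yl)-4-iodo-3-methylbut-3-en-1-ol
Conditions: Me3Al, Cp2ZrCl2, CH2Cl2, 0 °C → rt; I2, THF, −30 °C
Reagents that add atoms: trimethylaluminium, C[Al](C)C; iodine, II
Why: Zirconium-catalysed syn-carboalumination of the terminal alkyne (methyl to the internal carbon) and iodinolysis with retention give the E-2-methylalkenyl iodide, that is the C10=C11 alkene with its methyl group; the hindered terminal alkene does not react.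

**Union and endgame**

Step 21
Reactants: 20 (2S,3R)-1-{[tert-butyl(dimethyl)silyl]oxy}-2-(iodomethyl)-3-methylhex-5-en-3-ol, 30 (2S,3E)-2-(2,2-dimethylbut-3-en-1-yl)-4-iodo-3-methylbut-3-en-1-ol
Product: 32 (2S,3E,6S,7R)-6-({[tert-butyl(dimethyl)silyl]oxy}methyl)-2-(2,2-dimethylbut-3-en-1-yl)-3,7-dimethyldeca-3,9-diene-1,7-diol, via alkylzinc iodide 31 (not isolated)
Conditions: 20, Zn dust, LiCl, THF, 35 °C; then 30, Pd(OAc)2 (5 mol%), SPhos, THF, rt → 40 °C
Reagents that add atoms: none
Why: Zinc insertion into the primary iodide and Negishi sp3–sp2 coupling with the alkenyl iodide forge C9–C10 with retention of the E geometry; alkylzinc halides tolerate the hindered tertiary hydroxyl and the primary hydroxyl of the partner.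

Step 22
Reactants: 32 (2S,3E,6S,7R)-6-({[tert-butyl(dimethyl)silyl]oxy}methyl)-2-(2,2-dimethylbut-3-en-1-yl)-3,7-dimethyldeca-3,9-diene-1,7-diol
Product: 33 (2S,3E,6S,7R)-2-(2,2-dimethylbut-3-en-1-yl)-6-(hydroxymethyl)-3,7-dimethyldeca-3,9-diene-1,7-diol
Conditions: Bu4NF, THF, 0 °C → rt
Reagents that add atoms: none
Why: Fluoride cleaves the primary silyl ether and frees the second methylene arm.

Step 23
Reactants: 33 (2S,3E,6S,7R)-2-(2,2-dimethylbut-3-en-1-yl)-6-(hydroxymethyl)-3,7-dimethyldeca-3,9-diene-1,7-diol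
Product: 34 (4R,5R,7E,9S)-5,9-bis(iodomethyl)-4,8,11,11-tetramethyltrideca-1,7,12-trien-4-ol
Conditions: I2, PPh3, imidazole, CH2Cl2, 0 °C
Reagents that add atoms: iodine, II
Why: Twofold Appel-type iodination of the two primary alcohols; the tertiary alcohol is inert.

Step 24
Reactants: 34 (4R,5R,7E,9S)-5,9-bis(iodomethyl)-4,8,11,11-tetramethyltrideca-1,7,12-trien-4-ol, 8 5-bromo-2-methoxy-4-methyl-6-[2-(trimethylsilyl)ethoxy]cyclohepta-2,4,6-trien-1-one (two molar equivalents are incorporated, one at each CH2ZnI group)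
Product: 36 (4R,5S,7E,9R)-5,9-bis(ArSE-methyl)-4,8,11,11-tetramethyltrideca-1,7,12-trien-4-ol, via bis(alkylzinc iodide) 35 (not isolated)
Conditions: 34, Zn dust, LiCl, THF, 35 °C; then 8 (2.4 equiv), Pd2(dba)3 (5 mol%), SPhos, THF/N-methylpyrrolidone, 50 °C
Reagents that add atoms: second equivalent of 8, 5-bromo-2-methoxy-4-methyl-6-[2-(trimethylsilyl)ethoxy]cyclohepta-2,4,6-trien-1-one, Cc1cc(OC)c(=O)cc(OCC[Si](C)(C)C)c1Br
Why: Twofold zinc insertion and twofold Negishi coupling, each CH2ZnI group taking up one molecule of the bromotropone, attach both seven-membered rings to their methylene groups in one operation; a bulky dialkylbiarylphosphine serves the doubly ortho-substituted C–Br bond, and cross-coupling of bromotropolone ethers is established.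

Step 25
Reactants: 36 (4R,5S,7E,9R)-5,9-bis(ArSE-methyl)-4,8,11,11-tetramethyltrideca-1,7,12-trien-4-ol
Product: 37 (2R,3S)-7-methoxy-2,5-dimethyl-2-(prop-2-en-1-yl)-3-[(2E,4R)-4-(ArSE-methyl)-3,6,6-trimethylocta-2,7-dien-1-yl]-3,4-dihydrocyclohepta[b]pyran-8(2H)-one
Conditions: NaH, THF, 0 °C → rt
Reagents that add atoms: none
Why: The C7 tertiary alkoxide adds to C6′ of the neighbouring 3-alkoxytropone (a vinylogous ester) and expels 2-(trimethylsilyl)ethoxide; this intramolecular addition–elimination closes the ring-B dihydropyran with retention at C7, while ring A has no hydroxyl within reach and any exchange of its alkoxy group is degenerate.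

Step 26
Reactants: 37 (2R,3S)-7-methoxy-2,5-dimethyl-2-(prop-2-en-1-yl)-3-[(2E,4R)-4-(ArSE-methyl)-3,6,6-trimethylocta-2,7-dien-1-yl]-3,4-dihydrocyclohepta[b]pyran-8(2H)-one
Product: 38 (2R,3R)-7-methoxy-2,5-dimethyl-3-({(2S,3S)-3-methyl-3-[(2R)-1-(ArSE)-4,4-dimethylhex-5-en-2-yl]oxiran-2-yl}methyl)-2-(prop-2-en-1-yl)-3,4-dihydrocyclohepta[b]pyran-8(2H)-one
Conditions: 1,2:4,5-di-O-isopropylidene-β-L-erythro-2,3-hexodiulo-2,6-pyranose (L-fructose-derived ketone, 0.3 equiv), KHSO5 (as 2KHSO5·KHSO4·K2SO4), K2CO3, Bu4NHSO4, aq. Na2B4O7, MeCN/CH2(OMe)2, 0 °C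
Reagents that add atoms: potassium peroxymonosulfate, [K+].[O-]S(=O)(=O)OO
Why: Shi epoxidation: the chiral dioxirane epoxidises the electron-rich trisubstituted E-alkene in preference to the two monosubstituted alkenes and the push–pull tropone double bonds, and its spiro transition state selects the face that gives the (10S,11S)-epoxide under reagent control in an open-chain substrate.

Step 27
Reactants: 38 (2R,3R)-7-methoxy-2,5-dimethyl-3-({(2S,3S)-3-methyl-3-[(2R)-1-(ArSE)-4,4-dimethylhex-5-en-2-yl]oxiran-2-yl}methyl)-2-(prop-2-en-1-yl)-3,4-dihydrocyclohepta[b]pyran-8(2H)-one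
Product: 39 (1R,4E,7R,8R,10S,11S)-10,11-epoxy macrocycle: eleven-membered ring fused at C7/C8 to the ring-B 7-methoxy-5-methylcyclohepta[b]pyran-8-one, with the ArSE-methyl group on C1
Conditions: second-generation Grubbs catalyst (15 mol%), toluene (0.5 mM), 80 °C
Reagents that add atoms: none
Why: Ring-closing metathesis of the two terminal alkenes closes the eleven-membered ring; because the trisubstituted alkene is already an epoxide no six-membered ring can form, and the quaternary C3 next to the new alkene should enforce the E geometry under equilibrating conditions.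

Step 28
Reactants: 39 (1R,4E,7R,8R,10S,11S)-10,11-epoxy macrocycle with the ArSE-methyl group on C1
Product: 40 (1R,4E,7R,8R,10S,11S)-10,11-epoxy macrocycle carrying on the C1 methylene the free 6-hydroxy-2-methoxy-4-methyl-1-oxocyclohepta-2,4,6-trien-5-yl group (key-step precursor)
Conditions: Bu4NF, THF, 0 °C; pH 6 phosphate buffer; used at once
Reagents that add atoms: none
Why: Fluoride-induced fragmentation of the 2-(trimethylsilyl)ethyl vinylogous ester (loss of ethene and Me3SiF) frees the 6′-hydroxyl under non-acidic conditions that leave the epoxide intact.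

Step 29
Reactants: 40 (1R,4E,7R,8R,10S,11S)-10,11-epoxy macrocycle with pendant hydroxytropone
Product: 41 (1R,7R,8R,10S,11R)-bis(tropolone methyl ether) of the target, with both dihydropyrans closed and the free C10 hydroxyl
Conditions: (+)-camphor-10-sulfonic acid (0.2 equiv), CH2Cl2, −20 → 0 °C
Reagents that add atoms: none
Why: The sulfonic acid protonates the epoxide oxygen, the C11–O bond is polarised because C11 is tertiary, and the 6′-oxygen of the hydroxytropone (a vinylogous carboxylic acid tethered through C1 and its methylene) attacks C11 from the face opposite the departing oxygen in a borderline SN2 process, after which the proton is lost. The closest known reaction type is the acid-catalysed cyclisation of phenols and enolised 1,3-diones onto pendant trisubstituted epoxides to give 3-hydroxy-2,2-dialkylchromans. The dihydropyran is closed in the 6-exo mode, the breaking C11–O bond lying outside the new ring. C11 is set by inversion of the reagent-defined (11S) epoxide carbon and becomes R, while C10 keeps its C–O bond and its S configuration, so both centres trace back to the Shi epoxidation of the E-alkene. The step needs attack at C11 rather than 7-endo attack at C10, hydride shift, or capture of the developing cation by the C4=C5 alkene across the ring; Markovnikov polarisation towards the tertiary carbon, a tether that puts only C11 within reach of the oxygen, and the low temperature and catalytic acid that the acidic nucleophile allows should secure this.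

Step 30
Reactants: 41 (1R,7R,8R,10S,11R)-bis(tropolone methyl ether) of the target
Product: 42 CNP0283947.4 (target), (1R,7R,8R,10S,11R)
Conditions: LiCl, DMF, 110 °C; dilute aq. HCl work-up
Reagents that add atoms: none
Why: Chloride demethylates both vinylogous methyl esters (tropolone methyl ethers) by SN2 attack at the methyl groups, conditions under which the tertiary pyran ethers, the secondary alcohol and the alkene are inert.

**Compound list**

1 | 2-methylphenol | Cc1ccccc1O | starting material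
2 | 1-methyl-2-[2-(trimethylsilyl)ethoxy]benzene | Cc1ccccc1OCC[Si](C)(C)C | intermediate
3 | 1-methyl-2-[2-(trimethylsilyl)ethoxy]cyclohexa-1,4-diene | CC1=C(OCC[Si](C)(C)C)CC=CC1 | intermediate
4 | 7,7-dibromo-1-methyl-6-[2-(trimethylsilyl)ethoxy]bicyclo[4.1.0]hept-3-ene (racemic) | CC12CC=CCC1(OCC[Si](C)(C)C)C2(Br)Br | intermediate
5 | 7,7-dibromo-1-methyl-6-[2-(trimethylsilyl)ethoxy]bicyclo[4.1.0]heptane-3,4-diol (racemic cis-diol) | CC12CC(O)C(O)CC1(OCC[Si](C)(C)C)C2(Br)Br | intermediate
6 | 7,7-dibromo-1-methyl-6-[2-(trimethylsilyl)ethoxy]bicyclo[4.1.0]heptane-3,4-dione (racemic) | CC12CC(=O)C(=O)CC1(OCC[Si](C)(C)C)C2(Br)Br | intermediate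
7 | 5-bromo-2-hydroxy-4-methyl-6-[2-(trimethylsilyl)ethoxy]cyclohepta-2,4,6-trien-1-one | Cc1cc(O)c(=O)cc(OCC[Si](C)(C)C)c1Br | intermediate
8 | 5-bromo-2-methoxy-4-methyl-6-[2-(trimethylsilyl)ethoxy]cyclohepta-2,4,6-trien-1-one | Cc1cc(OC)c(=O)cc(OCC[Si](C)(C)C)c1Br | intermediate
9 | {[tert-butyl(dimethyl)silyl]oxy}acetaldehyde | O=CCO[Si](C)(C)C(C)(C)C | starting material
10 | ethyl 2-(triphenylphosphoranylidene)propanoate | CCOC(=O)C(C)=P(c1ccccc1)(c1ccccc1)c1ccccc1 | starting material
11 | ethyl (2E)-4-{[tert-butyl(dimethyl)silyl]oxy}-2-methylbut-2-enoate | CCOC(=O)/C(C)=C/CO[Si](C)(C)C(C)(C)C | intermediate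
12 | (2E)-4-{[tert-butyl(dimethyl)silyl]oxy}-2-methylbut-2-en-1-ol | OC/C(C)=C/CO[Si](C)(C)C(C)(C)C | intermediate
13 | [(2R,3R)-3-({[tert-butyl(dimethyl)silyl]oxy}methyl)-2-methyloxiran-2-yl]methanol | OC[C@@]1(C)O[C@@H]1CO[Si](C)(C)C(C)(C)C | intermediate
14 | (2S,3S)-3-({[tert-butyl(dimethyl)silyl]oxy}methyl)-2-methylpent-4-ene-1,2-diol | OC[C@@](C)(O)[C@@H](C=C)CO[Si](C)(C)C(C)(C)C | intermediate
15 | (2S,3S)-3-({[tert-butyl(dimethyl)silyl]oxy}methyl)-2-hydroxy-2-methylpent-4-en-1-yl 4-methylbenzenesulfonate | Cc1ccc(cc1)S(=O)(=O)OC[C@@](C)(O)[C@@H](C=C)CO[Si](C)(C)C(C)(C)C | intermediate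
16 | tert-butyl(dimethyl){[(2S)-2-[(2S)-2-methyloxiran-2-yl]but-3-en-1-yl]oxy}silane | C=C[C@@H](CO[Si](C)(C)C(C)(C)C)[C@@]1(C)CO1 | intermediate
17 | (2S)-3-{[tert-butyl(dimethyl)silyl]oxy}-2-[(2S)-2-methyloxiran-2-yl]propanal | O=C[C@@H](CO[Si](C)(C)C(C)(C)C)[C@@]1(C)CO1 | intermediate
18 | (2S)-3-{[tert-butyl(dimethyl)silyl]oxy}-2-[(2S)-2-methyloxiran-2-yl]propan-1-ol | OC[C@@H](CO[Si](C)(C)C(C)(C)C)[C@@]1(C)CO1 | intermediate
19 | (2S,3R)-2-({[tert-butyl(dimethyl)silyl]oxy}methyl)-3-methylhex-5-ene-1,3-diol | OC[C@@H](CO[Si](C)(C)C(C)(C)C)[C@](C)(O)CC=C | intermediate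
20 | (2S,3R)-1-{[tert-butyl(dimethyl)silyl]oxy}-2-(iodomethyl)-3-methylhex-5-en-3-ol | IC[C@@H](CO[Si](C)(C)C(C)(C)C)[C@](C)(O)CC=C | intermediate
21 | methyl 3,3-dimethylpent-4-enoate | COC(=O)CC(C)(C)C=C | starting material
22 | 3,3-dimethylpent-4-enal | O=CCC(C)(C)C=C | intermediate
23 | ethyl (2E)-5,5-dimethylhepta-2,6-dienoate | CCOC(=O)/C=C/CC(C)(C)C=C | intermediate
24 | (2E)-5,5-dimethylhepta-2,6-dien-1-ol | OC/C=C/CC(C)(C)C=C | intermediate
25 | [(2S,3S)-3-(2,2-dimethylbut-3-en-1-yl)oxiran-2-yl]methanol | OC[C@@H]1O[C@H]1CC(C)(C)C=C | intermediate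
26 | (2R,3S)-5,5-dimethyl-3-[(trimethylsilyl)ethynyl]hept-6-ene-1,2-diol | OC[C@H](O)[C@H](C#C[Si](C)(C)C)CC(C)(C)C=C | intermediate
27 | (2S)-4,4-dimethyl-2-[(trimethylsilyl)ethynyl]hex-5-enal | O=C[C@H](C#C[Si](C)(C)C)CC(C)(C)C=C | intermediate
28 | (2S)-4,4-dimethyl-2-[(trimethylsilyl)ethynyl]hex-5-en-1-ol | OC[C@H](C#C[Si](C)(C)C)CC(C)(C)C=C | intermediate
29 | (2S)-2-ethynyl-4,4-dimethylhex-5-en-1-ol | OC[C@H](C#C)CC(C)(C)C=C | intermediate
30 | (2S,3E)-2-(2,2-dimethylbut-3-en-1-yl)-4-iodo-3-methylbut-3-en-1-ol | C/C(=C\I)[C@@H](CO)CC(C)(C)C=C | intermediate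
31 | alkylzinc iodide of 20: {(2S,3R)-2-({[tert-butyl(dimethyl)silyl]oxy}methyl)-3-hydroxy-3-methylhex-5-en-1-yl}zinc iodide | I[Zn]C[C@@H](CO[Si](C)(C)C(C)(C)C)[C@](C)(O)CC=C | intermediate
32 | (2S,3E,6S,7R)-6-({[tert-butyl(dimethyl)silyl]oxy}methyl)-2-(2,2-dimethylbut-3-en-1-yl)-3,7-dimethyldeca-3,9-diene-1,7-diol | C=CC[C@@](C)(O)[C@H](CO[Si](C)(C)C(C)(C)C)C/C=C(C)/[C@@H](CO)CC(C)(C)C=C | intermediate
33 | (2S,3E,6S,7R)-2-(2,2-dimethylbut-3-en-1-yl)-6-(hydroxymethyl)-3,7-dimethyldeca-3,9-diene-1,7-diol | C=CC[C@@](C)(O)[C@H](CO)C/C=C(C)/[C@@H](CO)CC(C)(C)C=C | intermediate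
34 | (4R,5R,7E,9S)-5,9-bis(iodomethyl)-4,8,11,11-tetramethyltrideca-1,7,12-trien-4-ol | C=CC[C@@](C)(O)[C@H](CI)C/C=C(C)/[C@@H](CI)CC(C)(C)C=C | intermediate
35 | bis(alkylzinc iodide) of 34 (both CH2I groups converted into CH2ZnI) | C=CC[C@@](C)(O)[C@H](C[Zn]I)C/C=C(C)/[C@@H](C[Zn]I)CC(C)(C)C=C | intermediate
36 | (4R,5S,7E,9R)-5,9-bis(ArSE-methyl)-4,8,11,11-tetramethyltrideca-1,7,12-trien-4-ol | C=CC[C@@](C)(O)[C@H](Cc1c(C)cc(OC)c(=O)cc1OCC[Si](C)(C)C)C/C=C(C)/[C@@H](Cc1c(C)cc(OC)c(=O)cc1OCC[Si](C)(C)C)CC(C)(C)C=C | intermediate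
37 | (2R,3S)-7-methoxy-2,5-dimethyl-2-(prop-2-en-1-yl)-3-[(2E,4R)-4-(ArSE-methyl)-3,6,6-trimethylocta-2,7-dien-1-yl]-3,4-dihydrocyclohepta[b]pyran-8(2H)-one | C=CC[C@@]1(C)Oc2cc(=O)c(OC)cc(C)c2C[C@@H]1C/C=C(C)/[C@@H](Cc1c(C)cc(OC)c(=O)cc1OCC[Si](C)(C)C)CC(C)(C)C=C | intermediate
38 | (2R,3R)-7-methoxy-2,5-dimethyl-3-({(2S,3S)-3-methyl-3-[(2R)-1-(ArSE)-4,4-dimethylhex-5-en-2-yl]oxiran-2-yl}methyl)-2-(prop-2-en-1-yl)-3,4-dihydrocyclohepta[b]pyran-8(2H)-one | C=CC[C@@]1(C)Oc2cc(=O)c(OC)cc(C)c2C[C@@H]1C[C@@H]1O[C@@]1(C)[C@@H](Cc1c(C)cc(OC)c(=O)cc1OCC[Si](C)(C)C)CC(C)(C)C=C | intermediate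
39 | (1R,4E,7R,8R,10S,11S)-10,11-epoxy macrocycle, ring B pyran-fused, ring A as its 6′-[2-(trimethylsilyl)ethyl] ether on the C1 methylene | Cc1cc(OC)c(=O)cc(OCC[Si](C)(C)C)c1C[C@H]1CC(C)(C)/C=C/C[C@@]3(C)Oc4cc(=O)c(OC)cc(C)c4C[C@@H]3C[C@@H]5O[C@@]15C | intermediate
40 | (1R,4E,7R,8R,10S,11S)-10,11-epoxy macrocycle with pendant 6′-hydroxytropone (key-step precursor) | Cc1cc(OC)c(=O)cc(O)c1C[C@H]1CC(C)(C)/C=C/C[C@@]3(C)Oc4cc(=O)c(OC)cc(C)c4C[C@@H]3C[C@@H]5O[C@@]15C | intermediate
41 | (1R,4E,7R,8R,10S,11R)-bis(tropolone methyl ether) of the target (key-step product) | Cc1cc(OC)c(=O)cc2c1C[C@H]1CC(C)(C)/C=C/C[C@@]3(C)Oc4cc(=O)c(OC)cc(C)c4C[C@@H]3C[C@H](O)[C@]1(C)O2 | intermediate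
42 | CNP0283947.4 | Cc1cc(=O)c(O)cc2c1C[C@H]1CC(C)(C)/C=C/C[C@@]3(C)Oc4cc(O)c(=O)cc(C)c4C[C@@H]3C[C@H](O)[C@]1(C)O2 | target

**Totals.** Total step count: 30. Longest linear sequence: 18 steps (steps 7–14 and 21–30, from 9 to 42).

**Steps most likely to fail**

1. Step 27 (ring-closing metathesis). After initiation at the allyl group, closure onto the vinyl group at the quaternary C3 may be slower than intermolecular metathesis, giving dimers and oligomers; the strained eleven-membered ring may also close with Z geometry.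
Fallback: this sets out from 20 and 30 and makes C4=C5 first and the ring second. Cross-metathesis of the allyl group of 20 with the hindered vinyl group of 30 (second-generation Grubbs catalyst, CH2Cl2, 40 °C, 30 in excess) should give the open-chain E,E-diene diiodide F1. Zinc insertion into its primary iodide gives the alkylzinc iodide F2, and palladium-catalysed intramolecular Negishi coupling with the alkenyl iodide at high dilution closes C9–C10 to the macrocyclic triene silyl ether F3. The operations of steps 22–25 then give in turn the macrocyclic triol F4, the bis-iodide F5, its bis(alkylzinc iodide) F6, the bis-troponyl macrocycle F7 (from two equivalents of 8) and, after alkoxide addition–elimination, the pyran-fused macrocyclic diene F8. Shi epoxidation of the trisubstituted alkene of F8 under the conditions of step 26 returns the route to 39.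

2. Step 29 (key step). The protonated epoxide may be captured across the ring by the C4=C5 alkene, may rearrange by hydride shift to the C10 ketone, or may be attacked at C10 (7-endo) instead of at C11.
Fallback: this sets out from 38 and moves the epoxide opening before the macrocyclisation, where no transannular alkene exists. Bu4NF frees the open-chain hydroxytropone epoxide F9. Camphorsulfonic acid in CH2Cl2 closes the ring-A dihydropyran by the same 6-exo opening with inversion at C11, giving the open-chain bis-pyran carbinol F10. Ring-closing metathesis of its two terminal alkenes (second-generation Grubbs catalyst, toluene, high dilution) returns the route to 41.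

3. Step 24 (twofold Negishi coupling). Transmetalation and reductive elimination at the doubly ortho-substituted C5′ may be slow, so that protodezincation, β-hydride elimination from the alkylpalladium intermediates, or radical cyclisation onto the terminal alkenes during zinc insertion consume the bis-zinc reagent.
Fallback: this sets out from 34 and replaces zinc by boron. Copper-catalysed borylation (CuI, PPh3, LiOMe, bis(pinacolato)diboron, DMF, rt) should give the bis(pinacol boronate) F11. KHF2 in MeOH/H2O converts it into the bis(potassium trifluoroborate) F12. Twofold sp3–sp2 Suzuki–Miyaura coupling with two equivalents of 8 (Pd(OAc)2, RuPhos, K2CO3, toluene/H2O, 85 °C) returns the route to 36.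

Further compounds
F1 | step 27 | cross-metathesis product of 20 and 30: open-chain (C4=C5 E, C10=C11 E) diene with primary iodide on the C9 carbon, alkenyl iodide at C10, silyl ether, tertiary and primary hydroxyl | IC[C@@H](CO[Si](C)(C)C(C)(C)C)[C@](C)(O)C/C=C/C(C)(C)C[C@H](CO)/C(C)=C/I
F2 | step 27 | alkylzinc iodide of F1 | I[Zn]C[C@@H](CO[Si](C)(C)C(C)(C)C)[C@](C)(O)C/C=C/C(C)(C)C[C@H](CO)/C(C)=C/I
F3 | step 27 | (1S,4E,7R,8S,10E)-8-({[tert-butyl(dimethyl)silyl]oxy}methyl)-1-(hydroxymethyl)-3,3,7,11-tetramethylcycloundeca-4,10-dien-7-ol (ring locants of the remarks) | CC1(C)/C=C/C[C@@](C)(O)[C@H](CO[Si](C)(C)C(C)(C)C)C/C=C(C)/[C@@H](CO)C1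
F4 | step 27 | macrocyclic triol: F3 without the silyl group | CC1(C)/C=C/C[C@@](C)(O)[C@H](CO)C/C=C(C)/[C@@H](CO)C1
F5 | step 27 | macrocyclic bis-iodide: both CH2OH groups of F4 as CH2I | CC1(C)/C=C/C[C@@](C)(O)[C@H](CI)C/C=C(C)/[C@@H](CI)C1
F6 | step 27 | bis(alkylzinc iodide) of F5 | CC1(C)/C=C/C[C@@](C)(O)[C@H](C[Zn]I)C/C=C(C)/[C@@H](C[Zn]I)C1
F7 | step 27 | macrocyclic diene-ol with ArSE-methyl groups on C1 and C8 | CC1(C)/C=C/C[C@@](C)(O)[C@H](Cc2c(C)cc(OC)c(=O)cc2OCC[Si](C)(C)C)C/C=C(C)/[C@@H](Cc2c(C)cc(OC)c(=O)cc2OCC[Si](C)(C)C)C1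
F8 | step 27 | macrocyclic (4E,10E)-diene with ring-B pyran closed and ArSE-methyl on C1 (the alkene corresponding to 39) | CC1(C)/C=C/C[C@@]2(C)Oc3cc(=O)c(OC)cc(C)c3C[C@@H]2C/C=C(C)/[C@@H](Cc2c(C)cc(OC)c(=O)cc2OCC[Si](C)(C)C)C1
F9 | step 29 | open-chain (10S,11S)-epoxide 38 with the ring-A 6′-hydroxyl free | C=CC[C@@]1(C)Oc2cc(=O)c(OC)cc(C)c2C[C@@H]1C[C@@H]1O[C@@]1(C)[C@@H](Cc1c(C)cc(OC)c(=O)cc1O)CC(C)(C)C=C
F10 | step 29 | open-chain bis-pyran (10S,11R)-carbinol with allyl on C7 and the 2,2-dimethylbut-3-enyl group on C1 | C=CC[C@@]1(C)Oc2cc(=O)c(OC)cc(C)c2C[C@@H]1C[C@H](O)[C@]1(C)Oc2cc(=O)c(OC)cc(C)c2C[C@H]1CC(C)(C)C=C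
F11 | step 24 | bis(pinacol boronate) of 34 (both CH2I groups as CH2B(pin)) | C=CC[C@@](C)(O)[C@H](CB1OC(C)(C)C(C)(C)O1)C/C=C(C)/[C@@H](CB1OC(C)(C)C(C)(C)O1)CC(C)(C)C=C
F12 | step 24 | bis(potassium trifluoroborate) of 34 | C=CC[C@@](C)(O)[C@H](C[B-](F)(F)F)C/C=C(C)/[C@@H](C[B-](F)(F)F)CC(C)(C)C=C.[K+].[K+]
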